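All runs come from a simulation from invented constants; scatter was added.

- Late in the epsilon run the electrophile readings fall more slowly than over the first 6.00 min, so a straight line from 15.0 min will not carry you to 40 min. You need the remainder in closed form.

in all of them: electrophile 0.30 M
- epsilon: nucleophile 0.80 equiv; free base 1.2 equiv; run made earlier
- Wednesday's: nucleophile 1.20 equiv; free base 1.20 equiv; time 40 min
- Thursday's: nucleophile 1.20 equiv; free base 2.40 equiv; time 40 min

epsilon run (percent of the electrophile charged)

| time / min | electrophile / % | product / % |
|---|---|---|
| 1.33 | 98.3 | 0.7 |
| 4.00 | 94.8 | 2.4 |
| 6.00 | 92.4 | 3.7 |
| 10.0 | 87.8 | 5.8 |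
| 15.0 | 83.1 | 7.8 |

(readings scatter by 0.3 percentage points)

- part of the electrophile that has reacted at the end, Wednesday's
- part of the electrophile that has reacted at the end, Thursday's
- what raising the equivalents of free base from its lowest to its highest value here does to the part of the electrophile that has reacted (changes below 5 percentage points count as none) (it rises / it falls / no change)

- percent here means electrophile units held: one homo dimer counts as two
- what is said of product includes idle adduct
- the earlier runs were read with a standard deviation of 0.3 percentage points
- steps that have been proposed: electrophile + nucleophile -> acid set free + product; nucleophile + acid set free <-> protonated nucleophile; acid set free + free base <-> salt of the base; free base <-> dormant form; nucleophile + product <-> idle adduct; 2 electrophile -> homo dimer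
- no earlier run changes the charge of free base; that part of a forecast is a guess

- At 15.0 min of the epsilon run, the electrophile lost exceeds the product by 9.10 %, which I read as electrophile units held in homo dimer.
- Let x be c(electrophile) over its charge. While c(nucleophile) stays near its charge, product formation is pseudo-first-order with constant a, and the homo dimer goes with x·x and constant d.
- Then dx/dt = −a·x − d·x·x, which integrates to x = a·E/(a + d − d·E), with E = exp(−a·t).
- Midway between the start and the last reading of the epsilon run, x is about 91.5 %. So the readings, with their scatter of 0.3 percentage points, give d = 0.00724 min⁻¹ and a = 0.00568 min⁻¹, the product constant at 0.80 equiv of nucleophile.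
- Wednesday's has the same electrophile charge, so d stays. Taking a as proportional to the nucleophile charge gives a = 0.00852 min⁻¹, E = 0.711 and 42.9 % reacted by my reckoning.
- My formula for x has no term in free base, and no earlier run changes its charge, so for Thursday's I can only guess a difference from Wednesday's of less than 5 points.
- The forecast says 41 % for Wednesday's, below my figure, and 42 % for Thursday's, hence no change: “doubling it should protect only a little nucleophile”.
- The flasks give 40.8 % on Wednesday's and 41.1 % on Thursday's, a change of 0.32 points, so no change, and the forecast held. At 40 min of Wednesday's, free nucleophile stood at 66 % of its charge. My product constant scaled to that share is 0.00562 min⁻¹ for that moment, not the 0.00852 min⁻¹ I held constant, and my figure lies 2.1 points above the flask.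

    electrophile + nucleophile → acid set free + product (k = 0.0270 M⁻¹ min⁻¹)
    nucleophile + acid set free ⇌ protonated nucleophile, settled at all times (K = 760 M⁻¹)
    acid set free + free base ⇌ salt of the base, settled at all times (K = 1000 M⁻¹)
    free base ⇌ dormant form (K = 0.344, k = 0.00535 min⁻¹)
    nucleophile + product ⇌ idle adduct, settled at all times (K = 1.82 M⁻¹)
    2 electrophile → homo dimer (k = 0.0117 M⁻¹ min⁻¹)

- Take the neighbour of Thursday's charged with 4.80 equiv of nucleophile. The product constant scales to a = 0.0341 min⁻¹, so E = 0.256 and x gives 77.9 % reacted at 40 min.
- That flask gives 75.0 %, with 66.5 % as product, its forms counted.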